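**Assumption:** the SMILES fixes the constitution (O4'-methyl, free O5'–H and O8–H) but carries no descriptor for the C7–C1' axis, the only stereogenic element. The route is therefore planned to the racemic biaryl, and the atropisomers are parted at the end on a chiral stationary phase.

Locants: isoquinoline atoms are unprimed (C1, N2, C3 … C8a). Naphthalene atoms are primed: C1' is the axis carbon, C2' carries the methyl group, C4' the methoxy group and C5' the hydroxyl group.

## The problem

1. The target is two flat bicycles, a 1,3-dimethylisoquinolin-8-ol and a peri-dioxygenated methylnaphthalene, joined by the single bond C7–C1'.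
2. That bond is an axis flanked by O8, the C2' methyl group and the peri C8'–H, so any aryl–aryl coupling across it is a hindered, tri-ortho-substituted case. There is no stereocentre elsewhere that could control the axis.
3. Regiochemistry is the real difficulty on both sides. The isoquinolinol is nucleophilic at C5 (para) as well as at C7 (ortho). The naphthalene has to be joined at C1', para to the methylated O4', and not at the positions activated by the free O5'–H.
4. Three phenolic oxygens must be told apart: O4' is methylated, while its peri neighbour O5' and the distant O8 stay free.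
5. The sensitive points are the electron-rich peri-dioxygenated naphthol (oxidation to quinones in base and air), the nitrogen N2 (quaternization by alkylating agents, binding of Lewis acids) and the acidic C1 methyl group (lateral metalation).
6. The feature that opens the problem lies in ring C1'–C2'–C3'–C4'–C4a'–C8a'. C1', C2' with its methyl group and C3' together are a 2-methylallyl unit. C4' is a carboxyl-level carbon on C4a', next to the carbon that bears O5'. C1' sits ortho to the free O8–H.
7. The three allyl carbons can therefore be delivered from O8 to C7 by a [3,3] shift, and the ring can be closed by C3' onto a C4' carbonyl group. C1' becomes aromatic only at that moment, so the axis is never made by joining two arenes.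

## Retrosynthesis

**O–alkyl bonds (21 ⇐ 20 ⇐ 19).** The isopropyl group on O5' and the methoxymethyl group on O8 are removed from 20, and the O4'–CH3 bond is cut to give 19. At the moment of methylation O4' is then the only free hydroxyl group, so the three oxygens are distinguished by the order of events and not by reagent selectivity. Methylating with O8–H free would rest on an acidity difference too small to trust. The forward steps are one Williamson methylation and one Lewis-acid dealkylation that must spare a methyl ether.

**C3'–C4', the key cut (19 ⇐ 16).** The naphthalene ring is opened between C3' and C4'. C4' returns to a diethylcarboxamide on C4a', C3' to the CH2 terminus of a 2-methylallyl group, and C1' to an sp3 methine that carries both arenes.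
- Against cutting C7–C1' here: that would be an aryl–aryl coupling, needing a halogen at C7 and a hindered catalytic step.
- Against cutting C2'–C3' (the aldol mode of the biosynthesis): it needs an acetyl group on C4a' and a methyl ketone at C2'. That ketone would have to come from the isopropenyl group by oxidative cleavage next to an electron-rich phenol, at the cost of a step and a carbon atom.
- Simplification: 16 has no naphthalene and no axis. It is a benzamide with a tertiary allylic methine.
- Forward demand: deprotonation at C1', attack through C3' on the amide carbonyl, loss of diethylamide and enolization.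

**C7–C1' (16 ⇐ 15 ⇐ 13).** After removal of the O8 protecting group (15), the C7–C1' bond is cut in the retro-Claisen sense. The allyl unit returns to O8 as the ether 13, with the double bond moved to C1'=C2'. Any intermolecular way of attaching this carbon to C7 would have to choose between C5 and C7 and between the two allyl termini; the shift from O8 decides both. The precursor 13 is held together by a simple O–CH2 bond. The forward reaction must tolerate an aryl group on the migrating terminus.

**O8–CH2 and the allyl fragment (13 ⇐ 6 + 12; 12 ⇐ 8 + 9; 8 ⇐ 7).** The ether bond is cut to the phenol 6 and the branched allylic carbonate 12. The branched isomer is chosen because it comes in one flask from the benzamide 8 and methacrolein 9 (through 10 and 11), and because a palladium allyl complex passes the phenoxide to the unsubstituted terminus. A linear allylic alcohol made by olefination and reduction would cost three more steps. Two fragments of similar size result, each two or three steps from a commercial benzene.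

**The pyridine ring of 6 (6 ⇐ 4 ⇐ 2 + 3; 2 ⇐ 1).** N2–C1 and N2–C3 are cut. Nitrogen returns to ammonia, C1 to an acetyl group and C3 to an alkyne carbon (through 5). The alkyne 4 comes from the triflate 2 and propyne 3, and 2 from the ketone 1, which already holds the oxygen pattern. Acid-mediated closures of the Bischler–Napieralski kind onto a 3-oxygenated ring would close para to oxygen and give the 6-oxygenated isomer. Here the 1,2,3-pattern is bought with 1.

## Roads not taken

**Alternative 1: biaryl cross-coupling (the obvious route).**
- Cut: C7–C1' between two finished bicycles.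
- Forward key step: Suzuki–Miyaura coupling of 7-bromo-8-(methoxymethoxy)-1,3-dimethylisoquinoline A1 with [4-methoxy-2-methyl-5-(propan-2-yloxy)naphthalen-1-yl]boronic acid A2 to give 20.
- Why the chosen plan is better:
  - The coupling is tri-ortho-substituted. Transmetalation and reductive elimination are slow, and protodeboronation of the electron-rich, doubly ortho-substituted A2 competes.
  - A1 needs bromine at C7, but electrophilic halogenation of 6 favours C5 (para, and an α-position of the bicycle). A1 would need its own regiocontrolled ring synthesis.
  - A2 needs a full naphthalene synthesis with the peri oxygens already differentiated and C1' halogenated selectively.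
  - The chosen route uses no halogenated bicycle. The regiochemistry at C7 follows from a sigmatropic shift and that at C1' from the ring construction.

**Alternative 2: dehydrogenative phenol coupling.**
- Cut: the same bond, with two C–H partners.
- Forward key step: anodic (or one-electron chemical) oxidative cross-coupling of 6 with 8-methoxy-6-methylnaphthalen-1-ol A3, giving 21 directly as in the biosynthesis.
- Why the chosen plan is better:
  - In A3 the free hydroxyl group activates C2 and C4 of its own ring, but the bond needed is para to the methoxy group on the other ring.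
  - The natural coupling occurs para to a free O4'–H. That would call for the isomer 8-methoxy-3-methylnaphthalen-1-ol A4, followed by an exchange of the methyl group between the peri oxygens.
  - 6 offers C5 besides C7, and homo-coupling and over-oxidation to quinones are open.
  - It is the shortest plan on paper, but no element of the structure steers either coupling site.

**Alternative 3: ester-bridged intramolecular arylation.**
- Cut: C7–C1', made inside a ring.
- Forward key step: the ester 1,3-dimethylisoquinolin-8-yl 1-bromo-4-methoxy-5-(propan-2-yloxy)naphthalene-2-carboxylate A5 undergoes palladium-catalysed intramolecular arylation at C7 to the six-membered biaryl lactone A6. Reductive ring opening gives the hydroxymethyl biaryl A7, whose CH2OH group must then be deoxygenated to the C2' methyl group.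
- Strengths: the tether guarantees C7, and the ring opening could be run with a chiral hydride to set the axis.
- Why the chosen plan is better: A5 needs the fully substituted bromonaphthoic acid, which is a long synthesis. The carboxyl carbon has to be taken down to a methyl group over two or three steps. The chosen route builds the naphthalene in the key step from a salicylamide and methacrolein with the C2' methyl group already in place. It gives up control of the axis in exchange.

Key step: step 9

## Route

**Step 1**
Reactants: 1 1-(2,6-dihydroxyphenyl)ethan-1-one
Product: 2 2-acetyl-3-hydroxyphenyl trifluoromethanesulfonate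
Conditions: Tf2O (1.0 equiv), pyridine, CH2Cl2, −78 to 0 °C
Reagents that add atoms: trifluoromethanesulfonic anhydride, O=S(=O)(OS(=O)(=O)C(F)(F)F)C(F)(F)F
Why: Mono-O-sulfonylation; after the first triflation the remaining hydroxyl group is locked in a hydrogen bond to the acetyl oxygen and is much less nucleophilic, so one equivalent should stop at the mono-triflate.

**Step 2**
Reactants: 2 2-acetyl-3-hydroxyphenyl trifluoromethanesulfonate; 3 propyne
Product: 4 1-[2-hydroxy-6-(prop-1-yn-1-yl)phenyl]ethan-1-one
Conditions: PdCl2(PPh3)2 (cat.), CuI (cat.), Et3N, DMF, 50 °C, sealed vessel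
Reagents that add atoms: none
Why: Sonogashira coupling; a triflate ortho to an acyl group undergoes oxidative addition readily, and the hydrogen-bonded phenol is tolerated.

**Step 3**
Reactants: 4 1-[2-hydroxy-6-(prop-1-yn-1-yl)phenyl]ethan-1-one
Product: 6 1,3-dimethylisoquinolin-8-ol, via ketimine 5 (not isolated)
Conditions: NH3 (7 M in MeOH), 100 °C, sealed tube
Reagents that add atoms: ammonia, N
Why: Annulation of an ortho-alkynyl aryl ketone with ammonia: condensation to the ortho-hydroxyaryl ketimine 5, then 6-endo-dig attack of the imine nitrogen on the alkyne and tautomerization; the 6-endo mode leads directly to the aromatic pyridine ring.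

**Step 4**
Reactants: 7 N,N-diethyl-2-hydroxybenzamide
Product: 8 N,N-diethyl-2-(propan-2-yloxy)benzamide
Conditions: 2-bromopropane, K2CO3, DMF, 60 °C
Reagents that add atoms: 2-bromopropane, CC(C)Br
Why: Williamson ether synthesis; the isopropyl ether is inert to alkyllithiums, is only a weak director of metalation, and is cleaved by BCl3 in the presence of a methyl ether.

**Step 5**
Reactants: 8 N,N-diethyl-2-(propan-2-yloxy)benzamide; 9 2-methylprop-2-enal (methacrolein)
Product: 12 1-[2-(diethylcarbamoyl)-3-(propan-2-yloxy)phenyl]-2-methylprop-2-en-1-yl methyl carbonate (racemic), via aryllithium 10 (not isolated), via lithium alkoxide 11 (not isolated)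
Conditions: s-BuLi, TMEDA, THF, −78 °C; then 9, −78 °C; then ClCO2Me, −78 to 0 °C
Reagents that add atoms: methyl chloroformate, COC(Cl)=O
Why: Directed ortho-metalation: the tertiary amide directs lithiation to its free ortho position, 1,2-addition of 10 to the enal gives alkoxide 11, and this is acylated in the same flask. The carbinol centre is racemic and is lost in step 6.

**Step 6**
Reactants: 6 1,3-dimethylisoquinolin-8-ol; 12 1-[2-(diethylcarbamoyl)-3-(propan-2-yloxy)phenyl]-2-methylprop-2-en-1-yl methyl carbonate
Product: 13 N,N-diethyl-2-[(1E)-3-[(1,3-dimethylisoquinolin-8-yl)oxy]-2-methylprop-1-en-1-yl]-6-(propan-2-yloxy)benzamide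
Conditions: Pd(PPh3)4 (cat.), THF, 40 °C
Reagents that add atoms: none
Why: Tsuji–Trost O-allylation: zerovalent palladium ionizes the carbonate to a 1-aryl-2-methylallyl complex, and the methoxide set free deprotonates the phenol. The phenoxide attacks the unsubstituted terminus, which is less hindered and leaves the alkene conjugated, giving the linear ether; the E geometry is expected but does not matter for step 7.

**Step 7**
Reactants: 13 N,N-diethyl-2-[(1E)-3-[(1,3-dimethylisoquinolin-8-yl)oxy]-2-methylprop-1-en-1-yl]-6-(propan-2-yloxy)benzamide
Product: 15 N,N-diethyl-2-[1-(8-hydroxy-1,3-dimethylisoquinolin-7-yl)-2-methylprop-2-en-1-yl]-6-(propan-2-yloxy)benzamide (racemic), via ortho-dienone 14 (not isolated)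
Conditions: PhNEt2, 190 °C, argon, sealed vessel
Reagents that add atoms: none
Why: Aromatic Claisen rearrangement: a [3,3] shift through a chair transition state breaks O8–CH2 and joins C7 to the aryl-bearing allyl terminus, and dienone 14 then tautomerizes. Only C7 can accept the group, because the other ortho position, C8a, is a ring fusion and the C7–C8 bond has the high double-bond character of a naphthalene α,β-bond. The new centre at C1' forms racemic and is erased in step 9; the basic solvent suppresses acid-catalysed addition of the phenol to the isopropenyl group.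

**Step 8**
Reactants: 15 N,N-diethyl-2-[1-(8-hydroxy-1,3-dimethylisoquinolin-7-yl)-2-methylprop-2-en-1-yl]-6-(propan-2-yloxy)benzamide
Product: 16 N,N-diethyl-2-{1-[8-(methoxymethoxy)-1,3-dimethylisoquinolin-7-yl]-2-methylprop-2-en-1-yl}-6-(propan-2-yloxy)benzamide (racemic)
Conditions: NaH, THF, 0 °C; then MOMCl, 0 °C to rt
Reagents that add atoms: chloromethyl methyl ether, COCCl
Why: O-alkylation of the preformed sodium phenoxide (Williamson type); forming the phenoxide first keeps the electrophile away from N2, which is in any case flanked by two methyl groups.

**Step 9**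
Reactants: 16 N,N-diethyl-2-{1-[8-(methoxymethoxy)-1,3-dimethylisoquinolin-7-yl]-2-methylprop-2-en-1-yl}-6-(propan-2-yloxy)benzamide
Product: 19 4-[8-(methoxymethoxy)-1,3-dimethylisoquinolin-7-yl]-3-methyl-8-(propan-2-yloxy)naphthalen-1-ol (racemic axis), via allyllithium 17 (not isolated), via naphthalen-1(2H)-one 18 (not isolated)
Conditions: LiN(iPr)2 (2.5 equiv), THF, −78 °C to rt; then aq. NH4Cl
Reagents that add atoms: none
Why: LiN(iPr)2 removes the doubly benzylic, allylic proton at C1' to give the delocalized allyllithium 17, whose C3' terminus adds to the carboxamide carbon C4' held ortho to it; loss of lithium diethylamide gives enone 18, which the amide base just released deprotonates at C3', so the sequence ends irreversibly at the naphtholate of 19. The closest known reaction type is the base-mediated cyclization of ortho-allyl N,N-dialkylbenzamides to 1-naphthols, here with an additional aryl group on the allylic carbon. Ring C1'–C2'–C3'–C4'–C4a'–C8a' closes by 6-exo-trig attack of the allyl anion terminus on the carbonyl group, forming bond C3'–C4'. No new stereocentre is formed: the racemic centre at C1' from step 7 is erased on deprotonation, and the C7–C1' axis appears without control when C1' becomes trigonal, so 19 is a racemate of atropisomers. Two selectivities are needed, C1'–H over the C1 methyl group of the isoquinoline and γ- over α-attack; the first rests on the higher acidity of a diarylmethine that is also allylic and on the reversibility of any lateral metalation, the second on ring size, since α-attack would close a four-membered ring. The amide is twisted out of the arene plane by its two ortho substituents and so presents its carbonyl π* lobe in that plane towards C3', which is why an amide otherwise inert to nucleophiles should accept this intramolecular one.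

**Step 10**
Reactants: 19 4-[8-(methoxymethoxy)-1,3-dimethylisoquinolin-7-yl]-3-methyl-8-(propan-2-yloxy)naphthalen-1-ol
Product: 20 7-[4-methoxy-2-methyl-5-(propan-2-yloxy)naphthalen-1-yl]-8-(methoxymethoxy)-1,3-dimethylisoquinoline
Conditions: NaH, DMF, 0 °C; then MeI (1.1 equiv), 0 °C to rt
Reagents that add atoms: iodomethane, CI
Why: Williamson O-methylation of the only free hydroxyl group; N2, flanked by the C1 and C3 methyl groups, is a poor nucleophile, and the limited amount of MeI should keep quaternization down.

**Step 11**
Reactants: 20 7-[4-methoxy-2-methyl-5-(propan-2-yloxy)naphthalen-1-yl]-8-(methoxymethoxy)-1,3-dimethylisoquinoline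
Product: 21 7-(5-hydroxy-4-methoxy-2-methylnaphthalen-1-yl)-1,3-dimethylisoquinolin-8-ol (ent-dioncophylleine A as drawn)
Conditions: BCl3 (excess), CH2Cl2, −78 to 0 °C; then MeOH; then HPLC on a chiral stationary phase
Reagents that add atoms: none
Why: Lewis-acid ether cleavage: BCl3 opens the acetal-type methoxymethyl ether and the secondary isopropyl ether (through the isopropyl cation) much faster than a methyl aryl ether, so O4'–CH3 should survive. The tri-ortho-substituted axis should be configurationally stable at room temperature, so the atropisomers can be separated and the wanted one assigned by circular dichroism.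

## Compound list

1 | 1-(2,6-dihydroxyphenyl)ethan-1-one | CC(=O)c1c(O)cccc1O | starting material
2 | 2-acetyl-3-hydroxyphenyl trifluoromethanesulfonate | CC(=O)c1c(O)cccc1OS(=O)(=O)C(F)(F)F | intermediate
3 | propyne | CC#C | starting material
4 | 1-[2-hydroxy-6-(prop-1-yn-1-yl)phenyl]ethan-1-one | CC#Cc1cccc(O)c1C(C)=O | intermediate
5 | 2-(1-iminoethyl)-3-(prop-1-yn-1-yl)phenol (ketimine) | CC#Cc1cccc(O)c1C(C)=N | intermediate (not isolated)
6 | 1,3-dimethylisoquinolin-8-ol | Cc1cc2cccc(O)c2c(C)n1 | intermediate
7 | N,N-diethyl-2-hydroxybenzamide | CCN(CC)C(=O)c1ccccc1O | starting material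
8 | N,N-diethyl-2-(propan-2-yloxy)benzamide | CCN(CC)C(=O)c1ccccc1OC(C)C | intermediate
9 | 2-methylprop-2-enal (methacrolein) | CC(=C)C=O | starting material
10 | [2-(diethylcarbamoyl)-3-(propan-2-yloxy)phenyl]lithium | CCN(CC)C(=O)c1c([Li])cccc1OC(C)C | intermediate (not isolated)
11 | lithium 1-[2-(diethylcarbamoyl)-3-(propan-2-yloxy)phenyl]-2-methylprop-2-en-1-olate | CCN(CC)C(=O)c1c(C(O[Li])C(C)=C)cccc1OC(C)C | intermediate (not isolated)
12 | 1-[2-(diethylcarbamoyl)-3-(propan-2-yloxy)phenyl]-2-methylprop-2-en-1-yl methyl carbonate (racemic) | CCN(CC)C(=O)c1c(C(OC(=O)OC)C(C)=C)cccc1OC(C)C | intermediate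
13 | N,N-diethyl-2-[(1E)-3-[(1,3-dimethylisoquinolin-8-yl)oxy]-2-methylprop-1-en-1-yl]-6-(propan-2-yloxy)benzamide | CCN(CC)C(=O)c1c(/C=C(\C)COc2cccc3cc(C)nc(C)c23)cccc1OC(C)C | intermediate
14 | N,N-diethyl-2-[1-(1,3-dimethyl-8-oxo-7,8-dihydroisoquinolin-7-yl)-2-methylprop-2-en-1-yl]-6-(propan-2-yloxy)benzamide (ortho-dienone) | CCN(CC)C(=O)c1c(C(C(C)=C)C2C=Cc3cc(C)nc(C)c3C2=O)cccc1OC(C)C | intermediate (not isolated)
15 | N,N-diethyl-2-[1-(8-hydroxy-1,3-dimethylisoquinolin-7-yl)-2-methylprop-2-en-1-yl]-6-(propan-2-yloxy)benzamide (racemic) | CCN(CC)C(=O)c1c(C(C(C)=C)c2ccc3cc(C)nc(C)c3c2O)cccc1OC(C)C | intermediate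
16 | N,N-diethyl-2-{1-[8-(methoxymethoxy)-1,3-dimethylisoquinolin-7-yl]-2-methylprop-2-en-1-yl}-6-(propan-2-yloxy)benzamide (racemic) | CCN(CC)C(=O)c1c(C(C(C)=C)c2ccc3cc(C)nc(C)c3c2OCOC)cccc1OC(C)C | intermediate
17 | C1'-lithio derivative of 16 (allyllithium) | CCN(CC)C(=O)c1c(C([Li])(C(C)=C)c2ccc3cc(C)nc(C)c3c2OCOC)cccc1OC(C)C | intermediate (not isolated)
18 | 4-[8-(methoxymethoxy)-1,3-dimethylisoquinolin-7-yl]-3-methyl-8-(propan-2-yloxy)naphthalen-1(2H)-one | CC(C)Oc1cccc2C(c3ccc4cc(C)nc(C)c4c3OCOC)=C(C)CC(=O)c12 | intermediate (not isolated)
19 | 4-[8-(methoxymethoxy)-1,3-dimethylisoquinolin-7-yl]-3-methyl-8-(propan-2-yloxy)naphthalen-1-ol (racemic axis) | CC(C)Oc1cccc2c(-c3ccc4cc(C)nc(C)c4c3OCOC)c(C)cc(O)c12 | intermediate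
20 | 7-[4-methoxy-2-methyl-5-(propan-2-yloxy)naphthalen-1-yl]-8-(methoxymethoxy)-1,3-dimethylisoquinoline (racemic axis) | COc1cc(C)c(-c2ccc3cc(C)nc(C)c3c2OCOC)c2cccc(OC(C)C)c12 | intermediate
21 | 7-(5-hydroxy-4-methoxy-2-methylnaphthalen-1-yl)-1,3-dimethylisoquinolin-8-ol | COc1cc(C)c(-c2ccc3cc(C)nc(C)c3c2O)c2cccc(O)c12 | target

## Step count and risk

Total: 11 steps. Longest linear sequence: 9 steps (1, 2, 3, 6, 7, 8, 9, 10, 11). Steps 4 and 5 form the side branch.

**Step 9 (key step).**
- Most likely failure: kinetic metalation of the C1 methyl group of the isoquinoline instead of C1'–H, or sluggish attack of the strongly delocalized, hindered allyl anion on the doubly ortho-substituted amide. In the second case the anion is reprotonated at C3' on work-up, and the alkene moves into conjugation with both arenes.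
- Fallback, from 16 back to 19, closing the same C3'–C4' bond without base:
  - Cp2Zr(H)Cl reduces the tertiary amide of 16 to the benzaldehyde F1.
  - Me2AlCl promotes an intramolecular carbonyl-ene (Prins-type) cyclization of the aldehyde with the 2-methylallyl group, giving the methylidene tetralol F2. Its diastereomers and double-bond isomers all converge.
  - Oxidation with Dess–Martin periodinane gives the methylidene tetralone F3, a non-aromatic tautomer of 19. Et3N should isomerize it to 19.

**Step 7.**
- Most likely failure: heterolysis of the cinnamyl-type ether with recombination at C5 or loss of the allyl group, or addition of the newly formed phenol to the isopropenyl group at 190 °C (dihydrofuran formation).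
- Fallback, from 6 back to 15, making the C7–C1' bond by carbonyl addition:
  - Magnesium-directed ortho-formylation of 6 (MgCl2, Et3N, paraformaldehyde, MeCN, reflux) gives the salicylaldehyde-type isoquinoline F4.
  - After deprotonation with NaH, addition of aryllithium 10 (made from 8 as in step 5) gives the ortho-hydroxy diarylcarbinol F5.
  - Excess isopropenylmagnesium bromide in THF eliminates the magnesium alkoxide to the ortho-quinone methide F6 and adds to it in the 1,4-sense, giving 15.

**Step 6.**
- Most likely failure: attack of the phenoxide at the aryl-bearing terminus, re-ionization of the product ether leading to C-allylation, or capture of the allyl complex by the neighbouring amide oxygen.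
- Fallback, from 8 back to 13, with the ether made by displacement on a preformed linear alcohol:
  - 8 is lithiated as in step 5 and 10 is quenched with DMF to give the formyl benzamide F7.
  - Wittig reaction with Ph3P=C(CH3)CO2Et gives the (E)-enoate F8.
  - iBu2AlH at −78 °C reduces the ester ahead of the hindered amide, giving the allylic alcohol F9.
  - Mitsunobu reaction with 6 (PPh3, diisopropyl azodicarboxylate) gives 13.

**Step 3.**
- Most likely failure: slow hydroamination of the unactivated alkyne by the hydrogen-bonded ketimine, with competing closure through the carbonyl oxygen.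
- Fallback, from 4 back to 6, which is the biosynthetic way of making the pyridine ring: acid-catalysed hydration of 4 (TsOH, wet MeCN, 80 °C; through the 2-benzopyrylium ion) gives the 1,5-diketone F10. NH4OAc in AcOH condenses F10 to 6, and the acidic medium holds back the competing aldol closure to a naphthalenediol.

## Further compounds

F1 | step 9 | 2-{1-[8-(methoxymethoxy)-1,3-dimethylisoquinolin-7-yl]-2-methylprop-2-en-1-yl}-6-(propan-2-yloxy)benzaldehyde | O=Cc1c(C(C(C)=C)c2ccc3cc(C)nc(C)c3c2OCOC)cccc1OC(C)C
F2 | step 9 | 4-[8-(methoxymethoxy)-1,3-dimethylisoquinolin-7-yl]-3-methylidene-8-(propan-2-yloxy)-1,2,3,4-tetrahydronaphthalen-1-ol (mixture of diastereomers) | OC1CC(=C)C(c2ccc3cc(C)nc(C)c3c2OCOC)c2cccc(OC(C)C)c12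
F3 | step 9 | 4-[8-(methoxymethoxy)-1,3-dimethylisoquinolin-7-yl]-3-methylidene-8-(propan-2-yloxy)-3,4-dihydronaphthalen-1(2H)-one | O=C1CC(=C)C(c2ccc3cc(C)nc(C)c3c2OCOC)c2cccc(OC(C)C)c12
F4 | step 7 | 8-hydroxy-1,3-dimethylisoquinoline-7-carbaldehyde | Cc1cc2ccc(C=O)c(O)c2c(C)n1
F5 | step 7 | N,N-diethyl-2-[hydroxy(8-hydroxy-1,3-dimethylisoquinolin-7-yl)methyl]-6-(propan-2-yloxy)benzamide (racemic) | CCN(CC)C(=O)c1c(C(O)c2ccc3cc(C)nc(C)c3c2O)cccc1OC(C)C
F6 | step 7 | N,N-diethyl-2-[(1,3-dimethyl-8-oxoisoquinolin-7(8H)-ylidene)methyl]-6-(propan-2-yloxy)benzamide (ortho-quinone methide) | CCN(CC)C(=O)c1c(C=C2C=Cc3cc(C)nc(C)c3C2=O)cccc1OC(C)C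
F7 | step 6 | N,N-diethyl-2-formyl-6-(propan-2-yloxy)benzamide | CCN(CC)C(=O)c1c(C=O)cccc1OC(C)C
F8 | step 6 | ethyl (2E)-3-[2-(diethylcarbamoyl)-3-(propan-2-yloxy)phenyl]-2-methylprop-2-enoate | CCOC(=O)/C(C)=C/c1cccc(OC(C)C)c1C(=O)N(CC)CC
F9 | step 6 | N,N-diethyl-2-[(1E)-3-hydroxy-2-methylprop-1-en-1-yl]-6-(propan-2-yloxy)benzamide | OC/C(C)=C/c1cccc(OC(C)C)c1C(=O)N(CC)CC
F10 | step 3 | 1-(2-acetyl-3-hydroxyphenyl)propan-2-one | CC(=O)Cc1cccc(O)c1C(C)=O
A1 | alternative 1 | 7-bromo-8-(methoxymethoxy)-1,3-dimethylisoquinoline | COCOc1c(Br)ccc2cc(C)nc(C)c12
A2 | alternative 1 | [4-methoxy-2-methyl-5-(propan-2-yloxy)naphthalen-1-yl]boronic acid | COc1cc(C)c(B(O)O)c2cccc(OC(C)C)c12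
A3 | alternative 2 | 8-methoxy-6-methylnaphthalen-1-ol | COc1cc(C)cc2cccc(O)c12
A4 | alternative 2 | 8-methoxy-3-methylnaphthalen-1-ol | COc1cccc2cc(C)cc(O)c12
A5 | alternative 3 | 1,3-dimethylisoquinolin-8-yl 1-bromo-4-methoxy-5-(propan-2-yloxy)naphthalene-2-carboxylate | COc1cc(C(=O)Oc2cccc3cc(C)nc(C)c23)c(Br)c2cccc(OC(C)C)c12
A6 | alternative 3 | six-membered biaryl lactone from A5 (O8–C(=O)–C2' bridge, C7–C1' bond closed) | COc1cc2C(=O)Oc3c(ccc4cc(C)nc(C)c34)-c2c2cccc(OC(C)C)c12
A7 | alternative 3 | 7-[2-(hydroxymethyl)-4-methoxy-5-(propan-2-yloxy)naphthalen-1-yl]-1,3-dimethylisoquinolin-8-ol | COc1cc(CO)c(-c2ccc3cc(C)nc(C)c3c2O)c2cccc(OC(C)C)c12
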